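# Proposed synthesis of (6S,7S,8R)-isolariciresinol (CID1023563)

Locants used throughout (tetralin numbering, also for open-chain intermediates): C1 is the aryl-bearing carbon, C2 and C3 carry the hydroxymethyl carbons C9' and C9, C4 is the benzylic CH2, and C4a/C8a are the fusion carbons. Ring A is the fused guaiacol ring (6-OMe, 7-OH), ring B the saturated ring, and "pendant ring" the 4-hydroxy-3-methoxyphenyl group on C1. In this numbering target 12 is (1R,2S,3S); read from the SMILES, the C1 aryl and the C3 CH2OH lie on one face and the C2 CH2OH on the other, so the arrangement is all-trans.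

## The problem

- Target 12 is a 1-aryltetralin whose ring B carries three contiguous stereocentres, C1 (R), C2 (S) and C3 (S), all-trans and therefore all pseudo-equatorial on the half-chair.
- C1 is a diarylmethine: it has no heteroatom, is not enolisable and cannot be corrected later. Its two aryl groups are nearly identical guaiacyl rings, so it must be set in a bond-forming event under firm control.
- C2 and C3 are different in kind. Each carries a CH2OH that is a reduced ester, so at the ester level both are epimerisable, and the all-trans isomer is the thermodynamic one. C1 can therefore control C2 and C3, but not the reverse.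
- Ring A is unsymmetrical only subtly: C8a (bonded to C1) is para to the OMe carbon C6, and C4a (bonded to C4) is para to the OH carbon C7. A route that functionalises a preformed 6,7-dioxygenated tetralin would have to tell C1 from C4.
- Both phenols are para to benzylic C–H bonds (C1–H for the pendant ring, C4–H2 for ring A) and invite oxidation to quinone methides, so they are kept as benzyl ethers until the last step.
- The enabling feature: at the ester oxidation level C9'–C2–C3–C9 is a succinate. Its central C2–C3 bond is the bond that oxidative coupling of two ester enolates makes, and the two arms carrying these enolates sit ortho to each other on ring A (on C8a and C4a).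

## Retrosynthesis

**12 ⇐ 11 ⇐ 10 (no C–C bond cut).** The two O–benzyl bonds and the oxidation level of C9/C9' are adjusted. Benzyl ethers survive strong base, the oxidant, alkoxide and hydride and leave by hydrogenolysis without touching a stereocentre. Raising C9/C9' to esters makes C2 and C3 enolisable. The forward steps are LiAlH4 reduction of diester 10 to diol 11 and hydrogenolysis to 12.

**10 ⇐ 9 (stereochemical simplification).** Because C2 and C3 of 10 are α to esters and C1 is not, 10 can come from any mixture 9 of C2/C3 epimers that has C1 (R). Methoxide equilibration should funnel them into the all-equatorial isomer. Only C1 then has to be made enantioselectively. The forward reaction needs an equilibrium that favours all-trans and a C1 that is inert to methoxide.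

**9 ⇐ 7 via 8 (cut C2–C3).** The neighbouring cuts are C1–C8a (Friedel–Crafts) and the pair C1–C2/C3–C4 ([4+2]); both require C2 and C3 to be controlled before or during ring formation. Cutting C2–C3 removes ring B and both epimerisable centres at once. It leaves acyclic diester 7 with a single stereocentre and two ester arms held ortho on ring A. The forward reaction is intramolecular oxidative coupling of bis-enolate 8, which must beat intermolecular coupling.

**7 ⇐ 5 + 6 (cut C1–pendant aryl).** C1 is the β-carbon of an ester, so the diarylmethine is the product of asymmetric conjugate arylation of cinnamate 5 with boronic acid 6. The other cut (C1–ring A) would need a hindered ortho-substituted ring-A boron reagent. Compound 5 is flat and achiral, and 6 is commercial. The forward reaction needs high facial selectivity on an ortho-substituted β-aryl enoate, with the saturated ester as a spectator.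

**5 ⇐ 3 + 4; 3 ⇐ 2 ⇐ 1 (cut C1–C8a as an sp2–sp2 bond, then C8a–Br).** A Heck reaction joins acrylate 4 to bromide 3. Bromination of 2 para to the OMe group is the single event that decides which ring-A carbon becomes C8a, and it uses the innate directing effects of the guaiacyl ring. Methyl dihydroferulate 1 already holds ring A, C4, C3, C9 and the OMe/OH pattern.

## Roads not taken

**Alternative 1:** the most obvious cut is C1–C8a. C2 and C3 are built first on a butyrolactone by conjugate addition of a ring-A benzyl anion equivalent to a chiral 5-alkoxybutenolide, with aldol trapping by the pendant aryl aldehyde, to give benzylic alcohol A1. Acid then ionises A1 and the cation closes onto ring A para to OMe. Stereochemical information has to travel C3 → C2 → C1 through three separate events and starts from a stoichiometric auxiliary. The benzyl anion needs a stabilising group that must be removed, and the lactone must still be reduced. The chosen plan sets C1 in one catalytic step, lets thermodynamics set the other two centres, and is several steps shorter.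

**Alternative 2:** cut C1–C2 and C3–C4 in a [4+2] sense. Photoenolisation of benzophenone A2 gives a diene that is trapped in situ by a fumarate diester of a chiral alcohol to give carbinol A3. Ionic hydrogenation at C1 and ester reduction follow. The cycloaddition sets C2 and C3, but C1 emerges as a tertiary carbinol whose configuration is discarded. C1 must then be set by hydride delivery to a planar diaryl cation under substrate control. Facial control on the dienophile rests on a stoichiometric auxiliary, and A2 needs its own regioselective acylation. In the chosen plan C1 is the one centre made with catalyst control and it is never ionised.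

**Alternative 3:** use the hidden C2 symmetry. In diester A4 the two benzylic CH2 groups are homotopic, so hydride abstraction by DDQ at either one gives a quinone methide that the other ring traps para to its OMe. Ring differentiation and the OMe/OH pattern come for free. However, A4 needs two equivalents of a chiral auxiliary or a double asymmetric hydrogenation. The oxidation also has to stop after one event, although the product has a doubly benzylic C1–H para to a free phenol and a second p-hydroxybenzylic CH2 at C4, so over-oxidation towards the dihydronaphthalene is built into the mechanism. The chosen plan forms the same succinate bond, but intramolecularly, on protected phenols, after C1 is fixed.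

Key step: step 5

Remarks on the chemistry (assumptions):
- Compounds 1, 4 and 6 are purchased.
- The ligand and auxiliary antipodes named are those that the accepted facial models predict for aryl delivery to the Si face of C1; the sense would be confirmed by correlation on 7.

## Route

Step 1
Reactants: 1 methyl 3-(4-hydroxy-3-methoxyphenyl)propanoate
Product: 2 methyl 3-[4-(benzyloxy)-3-methoxyphenyl]propanoate
Conditions: BnBr, K2CO3, DMF, 25 to 60 °C
Reagents that add atoms: benzyl bromide, BrCc1ccccc1
Why: Williamson ether synthesis on the phenoxide; the benzyl ether is chosen because it should survive LDA, CuBr2, NaOMe and LiAlH4 and leave by hydrogenolysis at the end.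

Step 2
Reactants: 2 methyl 3-[4-(benzyloxy)-3-methoxyphenyl]propanoate
Product: 3 methyl 3-[4-(benzyloxy)-2-bromo-5-methoxyphenyl]propanoate
Conditions: NBS, MeCN, 0 °C to rt, dark
Reagents that add atoms: N-bromosuccinimide, O=C1CCC(=O)N1Br
Why: Electrophilic aromatic bromination; the site para to OMe and ortho to the side chain (future C8a) is the most activated open position of a 4-alkyl-1,2-dialkoxybenzene, the site between chain and OMe being flanked on both sides and the site ortho to OBn lacking a para donor, so this step fixes the 6-OMe/7-O pattern of ring A.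

Step 3
Reactants: 3 methyl 3-[4-(benzyloxy)-2-bromo-5-methoxyphenyl]propanoate; 4 methyl acrylate
Product: 5 methyl (2E)-3-[5-(benzyloxy)-4-methoxy-2-(3-methoxy-3-oxopropyl)phenyl]prop-2-enoate
Conditions: Pd(OAc)2 (5 mol %), P(o-tol)3 (12 mol %), Et3N, DMF, 100 °C
Reagents that add atoms: none
Why: Heck reaction of an aryl bromide with an acrylate; syn-insertion and syn-β-hydride elimination should give the (E)-cinnamate, and the saturated ester arm is inert.

Step 4
Reactants: 5 methyl (2E)-3-[5-(benzyloxy)-4-methoxy-2-(3-methoxy-3-oxopropyl)phenyl]prop-2-enoate; 6 [4-(benzyloxy)-3-methoxyphenyl]boronic acid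
Product: 7 methyl (3R)-3-[4-(benzyloxy)-3-methoxyphenyl]-3-[5-(benzyloxy)-4-methoxy-2-(3-methoxy-3-oxopropyl)phenyl]propanoate
Conditions: [Rh(OH)((S)-BINAP)]2 (1.5 mol %), 6 (2 equiv), dioxane/H2O 10:1, 50 °C
Reagents that add atoms: none
Why: Rhodium-catalysed asymmetric conjugate addition of an arylboronic acid to a β-aryl enoate (Hayashi–Miyaura reaction): transmetalation to aryl–rhodium, enantio-determining insertion of the enoate and hydrolysis of the oxa-π-allyl species; C1 is set by the ligand, the (S)-BINAP complex being expected to deliver the aryl group to the Si face of the β-carbon to give (R), and the enantiomeric purity fixed here should be checked on 7.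

Step 5
Reactants: 7 methyl (3R)-3-[4-(benzyloxy)-3-methoxyphenyl]-3-[5-(benzyloxy)-4-methoxy-2-(3-methoxy-3-oxopropyl)phenyl]propanoate
Product: 9 dimethyl (1R)-7-(benzyloxy)-1-[4-(benzyloxy)-3-methoxyphenyl]-6-methoxy-1,2,3,4-tetrahydronaphthalene-2,3-dicarboxylate (mixture of C2/C3 epimers), via dilithium bis-enolate 8 (not isolated)
Conditions: LDA (2.2 equiv), THF, −78 °C; then CuBr2 (2.2 equiv), THF/DMF, −78 to 0 °C, 0.01 M
Reagents that add atoms: none
Why: LDA removes one α-proton from each ester CH2 (C2 and C3; C1–H and C4–H2 are far less acidic) to give bis-enolate 8; divalent copper bromide oxidises one enolate by single-electron transfer to an α-ester radical or its copper-bound equivalent, this adds to the carbon of the second enolate, and a second equivalent of CuBr2 oxidises the resulting radical anion to the diester. The closest known reaction type is the oxidative coupling of lithium ester enolates with divalent copper salts to succinates, including its intramolecular form that closes cycloalkane-1,2-dicarboxylates and its use for 2,3-dibenzylsuccinates. Ring B closes in the 6-exo-trig mode (C2 onto C3 of the C3=C9 enolate double bond, or the mirror sequence from C3), the two carbons being held 1,6 to each other by the ortho arms on C8a and C4a of ring A. C2 and C3 are the new stereocentres; a trans-diester with the C2 ester anti to the C1 aryl group is the likely kinetic preference, but no selectivity is required here because both centres are α to esters and are equilibrated in step 6 under the control of C1. The selectivities that are required are ring closure over intermolecular coupling, secured by high dilution and the ortho tether, and oxidation of the enolates in preference to the electron-rich arenes, secured by low temperature and two equivalents of oxidant. C1 has no acidic hydrogen under these conditions and its configuration should pass through unchanged.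

Step 6
Reactants: 9 dimethyl (1R)-7-(benzyloxy)-1-[4-(benzyloxy)-3-methoxyphenyl]-6-methoxy-1,2,3,4-tetrahydronaphthalene-2,3-dicarboxylate (mixture of C2/C3 epimers)
Product: 10 dimethyl (1R,2S,3S)-7-(benzyloxy)-1-[4-(benzyloxy)-3-methoxyphenyl]-6-methoxy-1,2,3,4-tetrahydronaphthalene-2,3-dicarboxylate
Conditions: NaOMe (0.3 equiv), MeOH/THF, 65 °C
Reagents that add atoms: none
Why: Thermodynamic epimerisation through the ester enolates; C2 and C3 equilibrate while the diarylmethine C1 cannot, so all epimers should converge on the isomer with the aryl group and both esters pseudo-equatorial (C2 ester trans to aryl, C3 ester trans to C2 ester), and methoxide with methyl esters makes ester exchange degenerate.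

Step 7
Reactants: 10 dimethyl (1R,2S,3S)-7-(benzyloxy)-1-[4-(benzyloxy)-3-methoxyphenyl]-6-methoxy-1,2,3,4-tetrahydronaphthalene-2,3-dicarboxylate
Product: 11 [(1R,2S,3S)-7-(benzyloxy)-1-[4-(benzyloxy)-3-methoxyphenyl]-6-methoxy-1,2,3,4-tetrahydronaphthalene-2,3-diyl]dimethanol
Conditions: LiAlH4, THF, 0 °C to rt
Reagents that add atoms: none
Why: Hydride reduction of both esters to primary alcohols, which is fast relative to enolisation, so C2 and C3 should keep their configuration and are no longer epimerisable afterwards.

Step 8
Reactants: 11 [(1R,2S,3S)-7-(benzyloxy)-1-[4-(benzyloxy)-3-methoxyphenyl]-6-methoxy-1,2,3,4-tetrahydronaphthalene-2,3-diyl]dimethanol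
Product: 12 (6S,7S,8R)-8-(4-hydroxy-3-methoxyphenyl)-6,7-bis(hydroxymethyl)-3-methoxy-5,6,7,8-tetrahydronaphthalen-2-ol
Conditions: H2 (1 atm), Pd/C (10 wt %), MeOH/EtOAc, rt
Reagents that add atoms: none
Why: Hydrogenolysis of both benzyl aryl ethers over palladium on carbon; the C–C bonds at the diarylmethine and the benzylic CH2 are inert, so the free phenols appear only in the final, non-oxidising step.

## Compound list

1 | methyl 3-(4-hydroxy-3-methoxyphenyl)propanoate | COC(=O)CCc1ccc(O)c(OC)c1 | starting material
2 | methyl 3-[4-(benzyloxy)-3-methoxyphenyl]propanoate | COC(=O)CCc1ccc(OCc2ccccc2)c(OC)c1 | intermediate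
3 | methyl 3-[4-(benzyloxy)-2-bromo-5-methoxyphenyl]propanoate | COC(=O)CCc1cc(OC)c(OCc2ccccc2)cc1Br | intermediate
4 | methyl acrylate | C=CC(=O)OC | starting material
5 | methyl (2E)-3-[5-(benzyloxy)-4-methoxy-2-(3-methoxy-3-oxopropyl)phenyl]prop-2-enoate | COC(=O)CCc1cc(OC)c(OCc2ccccc2)cc1/C=C/C(=O)OC | intermediate
6 | [4-(benzyloxy)-3-methoxyphenyl]boronic acid | COc1cc(B(O)O)ccc1OCc1ccccc1 | starting material
7 | methyl (3R)-3-[4-(benzyloxy)-3-methoxyphenyl]-3-[5-(benzyloxy)-4-methoxy-2-(3-methoxy-3-oxopropyl)phenyl]propanoate | COc1cc([C@@H](CC(=O)OC)c2cc(OCc3ccccc3)c(OC)cc2CCC(=O)OC)ccc1OCc1ccccc1 | intermediate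
8 | dilithium bis-enolate of 7 | COc1cc([C@@H](C=C([O-])OC)c2cc(OCc3ccccc3)c(OC)cc2CC=C([O-])OC)ccc1OCc1ccccc1.[Li+].[Li+] | intermediate
9 | dimethyl (1R)-7-(benzyloxy)-1-[4-(benzyloxy)-3-methoxyphenyl]-6-methoxy-1,2,3,4-tetrahydronaphthalene-2,3-dicarboxylate (mixture of C2/C3 epimers) | COc1cc([C@@H]2c3cc(OCc4ccccc4)c(OC)cc3CC(C(=O)OC)C2C(=O)OC)ccc1OCc1ccccc1 | intermediate
10 | dimethyl (1R,2S,3S)-7-(benzyloxy)-1-[4-(benzyloxy)-3-methoxyphenyl]-6-methoxy-1,2,3,4-tetrahydronaphthalene-2,3-dicarboxylate | COc1cc([C@@H]2c3cc(OCc4ccccc4)c(OC)cc3C[C@H](C(=O)OC)[C@H]2C(=O)OC)ccc1OCc1ccccc1 | intermediate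
11 | [(1R,2S,3S)-7-(benzyloxy)-1-[4-(benzyloxy)-3-methoxyphenyl]-6-methoxy-1,2,3,4-tetrahydronaphthalene-2,3-diyl]dimethanol | COc1cc([C@@H]2c3cc(OCc4ccccc4)c(OC)cc3C[C@H](CO)[C@H]2CO)ccc1OCc1ccccc1 | intermediate
12 | (6S,7S,8R)-8-(4-hydroxy-3-methoxyphenyl)-6,7-bis(hydroxymethyl)-3-methoxy-5,6,7,8-tetrahydronaphthalen-2-ol | COc1cc([C@@H]2c3cc(O)c(OC)cc3C[C@H](CO)[C@H]2CO)ccc1O | target

## Step count and least certain steps

Total step count: 8. Longest linear sequence: 8 steps (1 to 12).

**Step 5 (key step).** Intermolecular coupling, simple α-bromination or reprotonation may compete with ring closure. The radical at C2 may also be lost by disproportionation next to the bulky C1 substituent. The cause is that the second bond-forming event must outrun bimolecular reactions of a reactive open-shell intermediate. The fallback closes the same bond in two two-electron steps; it sets out from 7 and comes back at 9. One equivalent of LDA (THF, −78 °C) followed by CBr4 should give the α-bromo ester methyl (3R)-3-[4-(benzyloxy)-3-methoxyphenyl]-3-[5-(benzyloxy)-2-(2-bromo-3-methoxy-3-oxopropyl)-4-methoxyphenyl]propanoate F1 from the less hindered enolate. Its regioisomer methyl (3R)-3-[4-(benzyloxy)-3-methoxyphenyl]-3-[5-(benzyloxy)-4-methoxy-2-(3-methoxy-3-oxopropyl)phenyl]-2-bromopropanoate F2 may form as well. The regiochemistry is immaterial: KOtBu in THF at 0 °C should enolise the other arm of either isomer and close ring B by intramolecular enolate alkylation (6-exo-tet) to 9.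

**Step 4.** Insertion into the ortho-substituted, electron-rich cinnamate may be slow, so that protodeboronation of 6 takes over, or the facial discrimination may be insufficient. The fallback uses auxiliary control; it sets out from 3 and comes back at 7.
- (4S)-3-Acryloyl-4-phenyl-1,3-oxazolidin-2-one F3 is made from the oxazolidinone and acryloyl chloride.
- A Heck reaction of F3 with 3 should give the cinnamoyl imide methyl 3-[4-(benzyloxy)-5-methoxy-2-[(1E)-3-oxo-3-[(4S)-2-oxo-4-phenyl-1,3-oxazolidin-3-yl]prop-1-en-1-yl]phenyl]propanoate F4.
- [4-(Benzyloxy)-3-methoxyphenyl]magnesium bromide F5 is made from purchased 1-(benzyloxy)-4-bromo-2-methoxybenzene and magnesium. Its addition with CuBr·SMe2 (20 mol %, THF, −40 °C) to the magnesium-chelated syn-s-cis imide, anti to the phenyl group, should give methyl 3-[4-(benzyloxy)-2-[(1R)-1-[4-(benzyloxy)-3-methoxyphenyl]-3-oxo-3-[(4S)-2-oxo-4-phenyl-1,3-oxazolidin-3-yl]propyl]-5-methoxyphenyl]propanoate F6.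
- NaOMe in MeOH at 0 °C then releases the auxiliary and gives 7.

**Step 6.** The convergence may be incomplete, with a 2,3-cis or 1,2-cis isomer persisting at equilibrium, because the penalty for one axial ester on the tetralin half-chair is modest. The fallback puts C2 and C3 under reagent control instead of thermodynamic control; it sets out from 7 and comes back at 11.
- LiOH in aqueous THF gives the diacid (3R)-3-[4-(benzyloxy)-3-methoxyphenyl]-3-[5-(benzyloxy)-2-(2-carboxyethyl)-4-methoxyphenyl]propanoic acid F7.
- DCC/DMAP with (4R)-4-benzyl-1,3-oxazolidin-2-one gives the bis-imide of F7 with two (4R)-4-benzyl-2-oxo-1,3-oxazolidin-3-yl groups F8.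
- LDA then CuBr2 couples the two imide enolates intramolecularly. Each auxiliary directs its own α-carbon in the sense known for homocoupling of such enolates, which should give the (1R,2S,3S)-tetralin-2,3-dicarbonyl bis-imide F9.
- LiBH4 cleaves both imides reductively to diol 11.

**Step 3.** Oxidative addition of zerovalent palladium into the electron-rich, ortho-substituted bromide may be slow and hydrodebromination may compete. The fallback replaces bromination and Heck coupling by formylation and olefination; it sets out from 2 and comes back at 5. Rieche formylation (Cl2CHOMe, SnCl4, CH2Cl2, −20 °C) para to OMe should give methyl 3-[4-(benzyloxy)-2-formyl-5-methoxyphenyl]propanoate F10. A Horner–Wadsworth–Emmons reaction with trimethyl phosphonoacetate (NaH, THF) then gives 5.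

## Further compounds

F1 | step 5 | methyl (3R)-3-[4-(benzyloxy)-3-methoxyphenyl]-3-[5-(benzyloxy)-2-(2-bromo-3-methoxy-3-oxopropyl)-4-methoxyphenyl]propanoate | COc1cc([C@@H](CC(=O)OC)c2cc(OCc3ccccc3)c(OC)cc2CC(Br)C(=O)OC)ccc1OCc1ccccc1
F2 | step 5 | methyl (3R)-3-[4-(benzyloxy)-3-methoxyphenyl]-3-[5-(benzyloxy)-4-methoxy-2-(3-methoxy-3-oxopropyl)phenyl]-2-bromopropanoate | COc1cc([C@@H](C(Br)C(=O)OC)c2cc(OCc3ccccc3)c(OC)cc2CCC(=O)OC)ccc1OCc1ccccc1
F3 | step 4 | (4S)-3-acryloyl-4-phenyl-1,3-oxazolidin-2-one | C=CC(=O)N1[C@@H](c2ccccc2)COC1=O
F4 | step 4 | methyl 3-[4-(benzyloxy)-5-methoxy-2-[(1E)-3-oxo-3-[(4S)-2-oxo-4-phenyl-1,3-oxazolidin-3-yl]prop-1-en-1-yl]phenyl]propanoate | COC(=O)CCc1cc(OC)c(OCc2ccccc2)cc1/C=C/C(=O)N1[C@@H](c2ccccc2)COC1=O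
F5 | step 4 | [4-(benzyloxy)-3-methoxyphenyl]magnesium bromide | COc1cc([Mg]Br)ccc1OCc1ccccc1
F6 | step 4 | methyl 3-[4-(benzyloxy)-2-[(1R)-1-[4-(benzyloxy)-3-methoxyphenyl]-3-oxo-3-[(4S)-2-oxo-4-phenyl-1,3-oxazolidin-3-yl]propyl]-5-methoxyphenyl]propanoate | COc1cc([C@@H](CC(=O)N2[C@@H](c3ccccc3)COC2=O)c2cc(OCc3ccccc3)c(OC)cc2CCC(=O)OC)ccc1OCc1ccccc1
F7 | step 6 | (3R)-3-[4-(benzyloxy)-3-methoxyphenyl]-3-[5-(benzyloxy)-2-(2-carboxyethyl)-4-methoxyphenyl]propanoic acid | COc1cc([C@@H](CC(=O)O)c2cc(OCc3ccccc3)c(OC)cc2CCC(=O)O)ccc1OCc1ccccc1
F8 | step 6 | bis-imide of F7 with two (4R)-4-benzyl-2-oxo-1,3-oxazolidin-3-yl groups | COc1cc([C@@H](CC(=O)N2[C@H](Cc3ccccc3)COC2=O)c2cc(OCc3ccccc3)c(OC)cc2CCC(=O)N2[C@H](Cc3ccccc3)COC2=O)ccc1OCc1ccccc1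
F9 | step 6 | (1R,2S,3S)-7-(benzyloxy)-1-[4-(benzyloxy)-3-methoxyphenyl]-6-methoxy-1,2,3,4-tetrahydronaphthalene-2,3-dicarbonyl bis[(4R)-4-benzyl-2-oxo-1,3-oxazolidin-3-yl] imide | COc1cc([C@@H]2c3cc(OCc4ccccc4)c(OC)cc3C[C@H](C(=O)N3[C@H](Cc4ccccc4)COC3=O)[C@H]2C(=O)N2[C@H](Cc3ccccc3)COC2=O)ccc1OCc1ccccc1
F10 | step 3 | methyl 3-[4-(benzyloxy)-2-formyl-5-methoxyphenyl]propanoate | COC(=O)CCc1cc(OC)c(OCc2ccccc2)cc1C=O
A1 | alternative 1 | (3R,4S)-4-[4-(benzyloxy)-3-methoxybenzyl]-3-[[4-(benzyloxy)-3-methoxyphenyl](hydroxy)methyl]oxolan-2-one (carbinol configuration immaterial) | O=C1OC[C@@H](Cc2ccc(OCc3ccccc3)c(OC)c2)[C@@H]1C(O)c1ccc(OCc2ccccc2)c(OC)c1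
A2 | alternative 2 | [5-(benzyloxy)-4-methoxy-2-methylphenyl][4-(benzyloxy)-3-methoxyphenyl]methanone | COc1cc(C(=O)c2cc(OCc3ccccc3)c(OC)cc2C)ccc1OCc1ccccc1
A3 | alternative 2 | dimethyl (1S,2R,3S)-7-(benzyloxy)-1-[4-(benzyloxy)-3-methoxyphenyl]-1-hydroxy-6-methoxy-1,2,3,4-tetrahydronaphthalene-2,3-dicarboxylate | COc1cc([C@]2(O)c3cc(OCc4ccccc4)c(OC)cc3C[C@H](C(=O)OC)[C@H]2C(=O)OC)ccc1OCc1ccccc1
A4 | alternative 3 | dimethyl (2S,3S)-2,3-bis(4-hydroxy-3-methoxybenzyl)butanedioate | COc1cc(C[C@H](C(=O)OC)[C@H](Cc2ccc(O)c(OC)c2)C(=O)OC)ccc1O
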